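## Retrosynthetic overview

1. Target 29 ⇐ chromium-mediated intramolecular allylation/lactonisation at C6–C7 of the lactol-masked (Z)-enal 26, which carries a 2-(bromomethyl)enoate. This closes the ten-membered ring and then the γ-lactone.
2. The (Z)-C4=C5 bond ⇐ six-membered ring-closing metathesis of a mixed acrolein acetal on O2 (a temporary dihydropyran). C2 and C3/C4/C15 ⇐ Keck allylation of enal 12.
3. The C7 allyl bromide ⇐ vinylalumination of the C7 aldehyde, then SN2′ bromination.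
4. 8-O-isobutyryl/9-O-acetyl ⇐ Sharpless epoxidation of a (Z)-allylic alcohol, titanium-mediated acetolysis at C9, acylation at C8.
5. C7–C10, C14, C1 and both alkene geometries ⇐ key step: 1,6-vinyl addition/ring opening of methyl coumalate. Ring order: dihydropyran (step 11), then carbocycle and lactone (step 16).

Assumption: methyl coumalate (a 6π-electron 2-pyranone made from malic acid) is taken as an inexpensive commercial heteroaromatic starting material.
Numbering in the text is that of the target: ring C1–C10 (C1=C10, C4=C5), lactone O–C6/C7–C11(=C13)–C12, C14 = CO2Me, C15 = CH2OH.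

## Route

Step 1
Reactants: 1 methyl coumalate (methyl 2-oxo-2H-pyran-5-carboxylate); 2 vinylmagnesium bromide
Product: 4 (2Z,4E)-4-(methoxycarbonyl)hepta-2,4,6-trienoic acid, via bromomagnesium pyranolate adduct 3 (not isolated)
Conditions: CuBr·SMe2 (10 mol%), THF, −78 °C; then 1 M HCl
Reagents that add atoms: none
Why: Proposed new method: the vinylcopper species adds to C6 of the pyranone (1,6- to the lactone, 1,4- to the ester) and the resulting dienolate expels the ring carboxylate (E1cB, formally a 6π ring opening), which keeps the ring-derived (Z)-C8=C9 bond and, through A(1,3) strain in the ester enolate, puts the vinyl group trans to CO2Me; the closest known reaction type is the Grignard/cuprate 1,6-addition–ring opening of 2H-pyran-2-one to (2Z,4E)-dienoic acids.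

Step 2
Reactants: 4 (2Z,4E)-4-(methoxycarbonyl)hepta-2,4,6-trienoic acid
Product: 6 methyl (2E)-2-[(1Z)-3-hydroxyprop-1-en-1-yl]penta-2,4-dienoate, via mixed carbonic anhydride 5 (not isolated)
Conditions: ClCO2Et, N-methylmorpholine, THF, −15 °C; then NaBH4, H2O, 0 °C
Reagents that add atoms: none
Why: Borohydride reduction of a mixed carbonic anhydride reduces only the carboxylic acid and leaves the methyl ester and the Z geometry untouched.

Step 3
Reactants: 6 methyl (2E)-2-[(1Z)-3-hydroxyprop-1-en-1-yl]penta-2,4-dienoate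
Product: 7 methyl (2E)-2-[(2R,3S)-3-(hydroxymethyl)oxiran-2-yl]penta-2,4-dienoate
Conditions: Ti(OiPr)4 (20 mol%), L-(+)-diisopropyl tartrate (24 mol%), t-BuOOH, 4 Å MS, CH2Cl2, −20 °C
Reagents that add atoms: tert-butyl hydroperoxide, CC(C)(C)OO
Why: Sharpless asymmetric epoxidation touches only the allylic-alcohol alkene, and the L-(+)-tartrate gives the (2S,3R)-cis-epoxy alcohol, which fixes C8 (S) and the precursor configuration of C9.

Step 4
Reactants: 7 methyl (2E)-2-[(2R,3S)-3-(hydroxymethyl)oxiran-2-yl]penta-2,4-dienoate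
Product: 8 methyl (2E)-2-[(1S,2S)-1-(acetyloxy)-2,3-dihydroxypropyl]penta-2,4-dienoate
Conditions: Ti(OiPr)4 (1.5 equiv), AcOH (3 equiv), CH2Cl2, 0 °C → rt
Reagents that add atoms: acetic acid, CC(=O)O
Why: Titanium-templated C3-selective opening of a 2,3-epoxy alcohol by carboxylate (Sharpless) is an SN2 inversion at the allylic C9, so the acetate arrives as 9S and the 8,9-diol relationship becomes threo.

Step 5
Reactants: 8 methyl (2E)-2-[(1S,2S)-1-(acetyloxy)-2,3-dihydroxypropyl]penta-2,4-dienoate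
Product: 10 methyl (2E)-2-[(1S,2S)-1-(acetyloxy)-2-[(2-methylpropanoyl)oxy]-3-[(triethylsilyl)oxy]propyl]penta-2,4-dienoate, via mono-TES hydroxy acetate 9 (not isolated)
Conditions: TESCl, imidazole, CH2Cl2, −40 °C; then iPrCOCl, pyridine, 0 °C
Reagents that add atoms: chlorotriethylsilane, CC[Si](CC)(CC)Cl; 2-methylpropanoyl chloride, CC(C)C(=O)Cl
Why: Primary-selective silylation followed by fast acylation of the remaining secondary hydroxyl under weak base (nucleophilic acyl substitution, outrunning 1,2-acetyl migration) puts the isobutyrate on O8 without touching a stereocentre.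

Step 6
Reactants: 10 the TES/isobutyrate/acetate dienoate
Product: 12 methyl (2E)-2-[(1S,2S)-1-(acetyloxy)-2-[(2-methylpropanoyl)oxy]-3-[(triethylsilyl)oxy]propyl]-4-oxobut-2-enoate, via secondary ozonide 11 (not isolated)
Conditions: O3 (1.0 equiv, saturated CH2Cl2 solution), CH2Cl2, −78 °C; then Me2S, −78 °C → rt
Reagents that add atoms: ozone, [O-][O+]=O
Why: Ozonolysis cleaves the only alkene without a directly attached ester (the terminal vinyl group) and gives the fumarate-type (E)-4-oxo-enoate, the thermodynamically favoured geometry, so any minor C1=C10 isomer from step 1 can equilibrate here.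

Step 7
Reactants: 13 2-methylprop-2-en-1-ol
Product: 15 2-[(tributylstannyl)methyl]prop-2-en-1-ol, via dilithio dianion 14 (not isolated)
Conditions: n-BuLi (2.2 equiv), TMEDA, Et2O–hexane, 0 °C → rt; then Bu3SnCl, −78 °C → rt; H2O
Reagents that add atoms: tributyltin chloride, CCCC[Sn](Cl)(CCCC)CCCC
Why: Alkoxide-directed allylic lithiation gives the O,C-dianion, which is stannylated on carbon (dianion alkylation).

Step 8
Reactants: 15 2-[(tributylstannyl)methyl]prop-2-en-1-ol
Product: 16 tert-butyl(dimethyl)({2-[(tributylstannyl)methyl]prop-2-en-1-yl}oxy)silane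
Conditions: TBSCl, imidazole, DMF, rt
Reagents that add atoms: tert-butyl(chloro)dimethylsilane, CC(C)(C)[Si](C)(C)Cl
Why: Standard silylation of the primary allylic alcohol (future C15–OH).

Step 9
Reactants: 12 the (E)-4-oxo-enoate; 16 the 2-substituted allylstannane
Product: 17 methyl (2E,4S)-2-[(1S,2S)-1-(acetyloxy)-2-[(2-methylpropanoyl)oxy]-3-[(triethylsilyl)oxy]propyl]-6-({[tert-butyl(dimethyl)silyl]oxy}methyl)-4-hydroxyhepta-2,6-dienoate
Conditions: (S)-BINOL (20 mol%), Ti(OiPr)4 (10 mol%), 4 Å MS, CH2Cl2, −20 °C; aq. NaHCO3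
Reagents that add atoms: none
Why: Keck asymmetric allylation: the (S)-BINOL–titanium Lewis acid directs the stannane to the Si face of the enal carbonyl (1,2-addition), which sets C2 as S under catalyst control and brings in C3, C4 and C15.

Step 10
Reactants: 17 the C2 homoallylic alcohol; 18 3,3-diethoxyprop-1-ene (acrolein diethyl acetal, excess)
Product: 19 the mixed acetal of 17, methyl (2E,4S)-…-4-[(1-ethoxyprop-2-en-1-yl)oxy]hepta-2,6-dienoate (both acetal epimers)
Conditions: PPTS (5 mol%), 5 Å MS, toluene, 45 °C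
Reagents that add atoms: none
Why: Acid-catalysed transacetalisation attaches C5 and C6 through O2; the new acetal centre is of no consequence because C6 becomes an aldehyde again in step 15.

Step 11
Reactants: 19 the mixed acrolein acetal
Product: 20 methyl (2E)-2-[(1S,2S)-1-(acetyloxy)-2-[(2-methylpropanoyl)oxy]-3-[(triethylsilyl)oxy]propyl]-3-[(2S)-4-({[tert-butyl(dimethyl)silyl]oxy}methyl)-6-ethoxy-3,6-dihydro-2H-pyran-2-yl]prop-2-enoate
Conditions: second-generation Grubbs catalyst (5 mol%), CH2Cl2, 40 °C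
Reagents that add atoms: none
Why: Ring-closing metathesis to a six-membered ring forms the trisubstituted C4=C5 bond with C3 and C6 necessarily cis, which is the geometry the target needs.

Step 12
Reactants: 20 the dihydropyran acetal
Product: 22 methyl (2E)-2-[(1S,2R)-1-(acetyloxy)-2-[(2-methylpropanoyl)oxy]-3-oxopropyl]-3-[(2S)-4-({[tert-butyl(dimethyl)silyl]oxy}methyl)-6-ethoxy-3,6-dihydro-2H-pyran-2-yl]prop-2-enoate, via alkoxysulfonium chloride 21 (not isolated)
Conditions: (COCl)2, DMSO, CH2Cl2, −78 → −40 °C; then iPr2NEt, −78 → −20 °C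
Reagents that add atoms: none
Why: Swern oxidation acts directly on the primary triethylsilyl ether (activated DMSO exchanges the silyl group), while the TBS ether, acetal and esters are inert; the hindered base and low temperature limit β-elimination of the 9-acetate.

Step 13
Reactants: 22 the C7 aldehyde; 23 methyl propiolate
Product: 24 methyl (2E)-2-[(1S,2S)-1-(acetyloxy)-3-hydroxy-4-(methoxycarbonyl)-2-[(2-methylpropanoyl)oxy]pent-4-en-1-yl]-3-[(2S)-4-({[tert-butyl(dimethyl)silyl]oxy}methyl)-6-ethoxy-3,6-dihydro-2H-pyran-2-yl]prop-2-enoate (both C7 epimers)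
Conditions: 23, DIBAL-H, N-methylmorpholine N-oxide, THF, 0 °C; then 22, 0 °C → rt; Rochelle salt
Reagents that add atoms: none
Why: Vinylalumination (the aluminium variant of the Morita–Baylis–Hillman reaction) adds the α-aluminoacrylate to the aldehyde without amine base, so the β-acetoxy aldehyde does not eliminate; the C7 carbinol configuration is irrelevant because it is erased in step 14.

Step 14
Reactants: 24 the Morita–Baylis–Hillman-type alcohol
Product: 25 methyl (2Z,4S,5S,6E)-5-(acetyloxy)-2-(bromomethyl)-6-(methoxycarbonyl)-4-[(2-methylpropanoyl)oxy]-7-[(2S)-4-({[tert-butyl(dimethyl)silyl]oxy}methyl)-6-ethoxy-3,6-dihydro-2H-pyran-2-yl]hepta-2,6-dienoate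
Conditions: NBS, Me2S, CH2Cl2, 0 °C → rt
Reagents that add atoms: N-bromosuccinimide, O=C1CCC(=O)N1Br
Why: Corey–Kim-type activation of the allylic alcohol and SN2′ delivery of bromide give the rearranged, thermodynamically preferred (Z)-2-(bromomethyl)enoate.

Step 15
Reactants: 25 the allyl bromide acetal
Product: 26 methyl (2Z,4S,5S,6E)-5-(acetyloxy)-2-(bromomethyl)-7-[(2S)-6-hydroxy-4-(hydroxymethyl)-3,6-dihydro-2H-pyran-2-yl]-6-(methoxycarbonyl)-4-[(2-methylpropanoyl)oxy]hepta-2,6-dienoate (lactol anomers)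
Conditions: 48% aq. HF, MeCN, 0 °C → rt
Reagents that add atoms: water, O
Why: Mild acid hydrolyses the allylic acetal and removes the TBS group in one operation; the enal stays masked as the six-membered lactol, so the (Z)-C4=C5 geometry cannot isomerise.

Step 16
Reactants: 26 the bromo lactol
Product: 29 the target, methyl (3aS,4S,5S,6E,8S,10E,11aR)-5-(acetyloxy)-8-hydroxy-10-(hydroxymethyl)-3-methylidene-4-[(2-methylpropanoyl)oxy]-2-oxo-2,3,3a,4,5,8,9,11a-octahydrocyclodeca[b]furan-6-carboxylate, via open hydroxy-enal 27 (not isolated), via macrocyclic hydroxy ester 28 (not isolated)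
Conditions: CrCl2 (10 equiv), THF–DMF (4:1), rt, slow addition to 2 mM; aq. NH4Cl
Reagents that add atoms: none
Why: Intramolecular Nozaki–Hiyama (chromium Barbier) allylation through a chair transition state gives the anti C6/C7 pair (6R,7S, trans-lactone), with the C8–O bond in the plane of the allyl unit and the ring tether on the attacked face so that C11 ends cis to O8, and the C6 alkoxide then lactonises onto the C12 methyl ester.

## Compound list

1 | methyl coumalate (methyl 2-oxo-2H-pyran-5-carboxylate) | COC(=O)C1=COC(=O)C=C1 | starting material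
2 | vinylmagnesium bromide | C=C[Mg]Br | starting material
3 | bromomagnesium 5-(methoxycarbonyl)-6-vinyl-6H-pyran-2-olate (racemic 1,6-adduct) | COC(=O)C1=CC=C(O[Mg]Br)OC1C=C | intermediate
4 | (2Z,4E)-4-(methoxycarbonyl)hepta-2,4,6-trienoic acid | OC(=O)/C=C\C(=C/C=C)C(=O)OC | intermediate
5 | (2Z,4E)-4-(methoxycarbonyl)hepta-2,4,6-trienoic ethyl carbonic anhydride | CCOC(=O)OC(=O)/C=C\C(=C/C=C)C(=O)OC | intermediate
6 | methyl (2E)-2-[(1Z)-3-hydroxyprop-1-en-1-yl]penta-2,4-dienoate | OC/C=C\C(=C/C=C)C(=O)OC | intermediate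
7 | methyl (2E)-2-[(2R,3S)-3-(hydroxymethyl)oxiran-2-yl]penta-2,4-dienoate | OC[C@@H]1O[C@@H]1\C(=C/C=C)C(=O)OC | intermediate
8 | methyl (2E)-2-[(1S,2S)-1-(acetyloxy)-2,3-dihydroxypropyl]penta-2,4-dienoate | OC[C@H](O)[C@@H](OC(C)=O)\C(=C/C=C)C(=O)OC | intermediate
9 | methyl (2E)-2-[(1S,2S)-1-(acetyloxy)-2-hydroxy-3-[(triethylsilyl)oxy]propyl]penta-2,4-dienoate | CC[Si](CC)(CC)OC[C@H](O)[C@@H](OC(C)=O)\C(=C/C=C)C(=O)OC | intermediate
10 | methyl (2E)-2-[(1S,2S)-1-(acetyloxy)-2-[(2-methylpropanoyl)oxy]-3-[(triethylsilyl)oxy]propyl]penta-2,4-dienoate | CC[Si](CC)(CC)OC[C@H](OC(=O)C(C)C)[C@@H](OC(C)=O)\C(=C/C=C)C(=O)OC | intermediate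
11 | methyl (2E)-2-[(1S,2S)-1-(acetyloxy)-2-[(2-methylpropanoyl)oxy]-3-[(triethylsilyl)oxy]propyl]-3-(1,2,4-trioxolan-3-yl)prop-2-enoate (ozonide) | CC[Si](CC)(CC)OC[C@H](OC(=O)C(C)C)[C@@H](OC(C)=O)\C(=C/C1OCOO1)C(=O)OC | intermediate
12 | methyl (2E)-2-[(1S,2S)-1-(acetyloxy)-2-[(2-methylpropanoyl)oxy]-3-[(triethylsilyl)oxy]propyl]-4-oxobut-2-enoate | CC[Si](CC)(CC)OC[C@H](OC(=O)C(C)C)[C@@H](OC(C)=O)\C(=C/C=O)C(=O)OC | intermediate
13 | 2-methylprop-2-en-1-ol (methallyl alcohol) | CC(=C)CO | starting material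
14 | dilithio dianion of 2-methylprop-2-en-1-ol (O-lithio, C-lithiomethyl) | [Li]CC(=C)CO[Li] | intermediate
15 | 2-[(tributylstannyl)methyl]prop-2-en-1-ol | CCCC[Sn](CCCC)(CCCC)CC(=C)CO | intermediate
16 | tert-butyl(dimethyl)({2-[(tributylstannyl)methyl]prop-2-en-1-yl}oxy)silane | CCCC[Sn](CCCC)(CCCC)CC(=C)CO[Si](C)(C)C(C)(C)C | intermediate
17 | methyl (2E,4S)-2-[(1S,2S)-1-(acetyloxy)-2-[(2-methylpropanoyl)oxy]-3-[(triethylsilyl)oxy]propyl]-6-({[tert-butyl(dimethyl)silyl]oxy}methyl)-4-hydroxyhepta-2,6-dienoate | CC[Si](CC)(CC)OC[C@H](OC(=O)C(C)C)[C@@H](OC(C)=O)\C(=C/[C@@H](O)CC(=C)CO[Si](C)(C)C(C)(C)C)C(=O)OC | intermediate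
18 | 3,3-diethoxyprop-1-ene (acrolein diethyl acetal) | C=CC(OCC)OCC | starting material
19 | methyl (2E,4S)-2-[(1S,2S)-1-(acetyloxy)-2-[(2-methylpropanoyl)oxy]-3-[(triethylsilyl)oxy]propyl]-6-({[tert-butyl(dimethyl)silyl]oxy}methyl)-4-[(1-ethoxyprop-2-en-1-yl)oxy]hepta-2,6-dienoate (acetal carbon: both epimers) | CC[Si](CC)(CC)OC[C@H](OC(=O)C(C)C)[C@@H](OC(C)=O)\C(=C/[C@@H](OC(OCC)C=C)CC(=C)CO[Si](C)(C)C(C)(C)C)C(=O)OC | intermediate
20 | methyl (2E)-2-[(1S,2S)-1-(acetyloxy)-2-[(2-methylpropanoyl)oxy]-3-[(triethylsilyl)oxy]propyl]-3-[(2S)-4-({[tert-butyl(dimethyl)silyl]oxy}methyl)-6-ethoxy-3,6-dihydro-2H-pyran-2-yl]prop-2-enoate (C6 of the pyran: both epimers) | CC[Si](CC)(CC)OC[C@H](OC(=O)C(C)C)[C@@H](OC(C)=O)\C(=C/[C@@H]1CC(CO[Si](C)(C)C(C)(C)C)=CC(OCC)O1)C(=O)OC | intermediate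
21 | dimethyl(alkoxy)sulfonium chloride of the C7 oxygen of 20 (TES replaced by SMe2+) | C[S+](C)OC[C@H](OC(=O)C(C)C)[C@@H](OC(C)=O)\C(=C/[C@@H]1CC(CO[Si](C)(C)C(C)(C)C)=CC(OCC)O1)C(=O)OC.[Cl-] | intermediate
22 | methyl (2E)-2-[(1S,2R)-1-(acetyloxy)-2-[(2-methylpropanoyl)oxy]-3-oxopropyl]-3-[(2S)-4-({[tert-butyl(dimethyl)silyl]oxy}methyl)-6-ethoxy-3,6-dihydro-2H-pyran-2-yl]prop-2-enoate | O=C[C@H](OC(=O)C(C)C)[C@@H](OC(C)=O)\C(=C/[C@@H]1CC(CO[Si](C)(C)C(C)(C)C)=CC(OCC)O1)C(=O)OC | intermediate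
23 | methyl propiolate | C#CC(=O)OC | starting material
24 | methyl (2E)-2-[(1S,2S)-1-(acetyloxy)-3-hydroxy-4-(methoxycarbonyl)-2-[(2-methylpropanoyl)oxy]pent-4-en-1-yl]-3-[(2S)-4-({[tert-butyl(dimethyl)silyl]oxy}methyl)-6-ethoxy-3,6-dihydro-2H-pyran-2-yl]prop-2-enoate (carbinol C7: both epimers) | C=C(C(=O)OC)C(O)[C@H](OC(=O)C(C)C)[C@@H](OC(C)=O)\C(=C/[C@@H]1CC(CO[Si](C)(C)C(C)(C)C)=CC(OCC)O1)C(=O)OC | intermediate
25 | methyl (2Z,4S,5S,6E)-5-(acetyloxy)-2-(bromomethyl)-6-(methoxycarbonyl)-4-[(2-methylpropanoyl)oxy]-7-[(2S)-4-({[tert-butyl(dimethyl)silyl]oxy}methyl)-6-ethoxy-3,6-dihydro-2H-pyran-2-yl]hepta-2,6-dienoate | COC(=O)/C(CBr)=C/[C@H](OC(=O)C(C)C)[C@@H](OC(C)=O)\C(=C/[C@@H]1CC(CO[Si](C)(C)C(C)(C)C)=CC(OCC)O1)C(=O)OC | intermediate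
26 | methyl (2Z,4S,5S,6E)-5-(acetyloxy)-2-(bromomethyl)-7-[(2S)-6-hydroxy-4-(hydroxymethyl)-3,6-dihydro-2H-pyran-2-yl]-6-(methoxycarbonyl)-4-[(2-methylpropanoyl)oxy]hepta-2,6-dienoate (lactol anomers) | COC(=O)/C(CBr)=C/[C@H](OC(=O)C(C)C)[C@@H](OC(C)=O)\C(=C/[C@@H]1CC(CO)=CC(O)O1)C(=O)OC | intermediate
27 | methyl (2Z,4S,5S,6E,8S,10E)-5-(acetyloxy)-2-(bromomethyl)-8-hydroxy-10-(hydroxymethyl)-6-(methoxycarbonyl)-4-[(2-methylpropanoyl)oxy]-12-oxododeca-2,6,10-trienoate (open form of 26; C3 and C6 of the target cis on C4=C5) | COC(=O)/C(CBr)=C/[C@H](OC(=O)C(C)C)[C@@H](OC(C)=O)\C(=C/[C@@H](O)C/C(CO)=C\C=O)C(=O)OC | intermediate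
28 | methyl (1E,3S,5E,7R,8S,9S,10S)-10-(acetyloxy)-3,7-dihydroxy-5-(hydroxymethyl)-8-(3-methoxy-3-oxoprop-1-en-2-yl)-9-[(2-methylpropanoyl)oxy]cyclodeca-1,5-diene-1-carboxylate | COC(=O)C(=C)[C@H]1[C@H](O)/C=C(/CO)C[C@H](O)/C=C(/C(=O)OC)[C@H](OC(C)=O)[C@H]1OC(=O)C(C)C | intermediate
29 | methyl (3aS,4S,5S,6E,8S,10E,11aR)-5-(acetyloxy)-8-hydroxy-10-(hydroxymethyl)-3-methylidene-4-[(2-methylpropanoyl)oxy]-2-oxo-2,3,3a,4,5,8,9,11a-octahydrocyclodeca[b]furan-6-carboxylate | C=C1C(=O)O[C@@H]2/C=C(/CO)C[C@H](O)/C=C(/C(=O)OC)[C@H](OC(C)=O)[C@@H](OC(=O)C(C)C)[C@@H]12 | target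

## Step count and risks

Total steps: 16. Longest linear sequence: 14 (steps 1–6 and 9–16; steps 7–8 make allylstannane 16).

The three steps most likely to fail:

Step 16. The ten-membered ring closure sets C6 and C7 only by substrate control. The allylchromium may also lose the β-isobutyrate, and the aldehyde is present only as the minor tautomer of the lactol.

Step 1. The new ring opening may suffer 1,2-attack on the lactone or ester, a second conjugate addition to the product, or loss of the sensitive triene acid. The fallback separates C–C bond formation from ring opening; it sets out from 1 and comes back at 4. Rhodium-catalysed conjugate vinylation with potassium vinyltrifluoroborate ([RhCl(cod)]2, dioxane–water, 40 °C) gives the isolable lactone methyl 2-oxo-6-vinyl-5,6-dihydro-2H-pyran-5-carboxylate F1. A separate DBU-induced E1cB opening (THF, 0 °C, then dilute acid) gives 4 under thermodynamic control of the C1=C10 geometry.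

Step 4. C9 is a pentadienyl-type position, so the titanium Lewis acid may cause ionisation (loss of configuration, SN2′ attack at C1 or C3) or acetyl migration in the diol. The fallback sets out from 7 and comes back at 9. The primary alcohol is silylated first (TESCl, imidazole, CH2Cl2, −20 °C) to give methyl (2E)-2-[(2R,3S)-3-{[(triethylsilyl)oxy]methyl}oxiran-2-yl]penta-2,4-dienoate F2. The epoxide is then opened without a Lewis acid by external acetate (CsOAc, AcOH, DMF, 50 °C), a plain SN2 inversion at the allylic C9, which is less deactivated than C8 next to the silyloxymethyl group. This gives 9, which is isobutyrylated to 10 as in the second half of step 5.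

Further compounds
F1 | step 1 | methyl 2-oxo-6-vinyl-5,6-dihydro-2H-pyran-5-carboxylate (racemic, cis/trans mixture) | COC(=O)C1C=CC(=O)OC1C=C
F2 | step 4 | methyl (2E)-2-[(2R,3S)-3-{[(triethylsilyl)oxy]methyl}oxiran-2-yl]penta-2,4-dienoate | CC[Si](CC)(CC)OC[C@@H]1O[C@@H]1\C(=C/C=C)C(=O)OC
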